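**Strategy.** Everything rests on cutting the C5–C6 ring-fusion bond, which bisects the ten-carbon perimeter C1–C2–C3–C4–C5–C9–C8–C7–C6–C10 shared by the seven- and five-membered rings; C9, the epoxide CH, is carried as a ketone so that C5 can be a diazo carbon. A dirhodium carbenoid at C5 then inserts into a transannular C6–H bond, forging both carbocycles and the C5/C6 stereocentres in one operation. Its precursor is a ten-membered α-diazo ketone already bearing the C1 isovanillate (phenol as TIPS ether), the C3 triethylsilyl ether, the C10 isopropyl and C8 methyl groups, assembled from (R)-linalool by two allylborations and ring-closing metathesis.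

Key step: step 13

**Remarks on the chemistry**
- Numbering: seven-membered ring C1(OAr)–C2–C3(Me)(OH)–C4–C5–C6–C10(iPr); five-membered ring C5–C9–C8(Me)–C7–C6; epoxide C8–C9. Locants in compound names refer to these core atoms. Ar′ = 4-methoxy-3-(triisopropylsilyloxy)phenyl; Ipc = isopinocampheyl derived from (+)-α-pinene.
- Relative configuration of the target: C1 ester, C3 hydroxyl and C10 isopropyl lie on one face of the seven-membered ring; H5 and H6 are trans; the epoxide oxygen is on the face of the five-membered ring syn to C4, the side of the C3 hydroxyl.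
- Design of the precursor: the C1 oxygen carries the final aroyl group from step 6 onward. It has no enolisable hydrogen, so it tolerates the enolate chemistry of steps 12–14, it deactivates C1–H, and no ester exchange is needed after the key step. C8 is set as one epimer so that a single macrocycle enters step 13.
- Assumption: the (−)-Ipc2B allyl reagents attack the aldehyde face that gives the R carbinol here, as in the crotyl series; were the sense opposite, the enantiomeric borane would be used.

**Route**

Step 1
Reactants: 1 (R)-linalool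
Product: 2 (R)-linalool triethylsilyl ether
Conditions: Et3SiOTf, 2,6-lutidine, CH2Cl2, −78 → 0 °C
Reagents that add atoms: triethylsilyl triflate, CC[Si](CC)(CC)OS(=O)(=O)C(F)(F)F
Why: O-silylation with a silyl triflate and a hindered pyridine base protects the tertiary allylic alcohol without ionising it, giving a non-nucleophilic C3 substituent that lasts until step 16 and leaves the stereocentre untouched.

Step 2
Reactants: 2 (R)-linalool triethylsilyl ether
Product: 4 (R)-3,7-dimethyl-3-(triethylsilyloxy)oct-6-en-1-ol, via B-alkyl-9-BBN adduct 3 (not isolated)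
Conditions: 9-BBN, THF, 0 °C → rt; then NaOH, H2O2, H2O, 0 °C → rt
Reagents that add atoms: hydrogen peroxide, OO
Why: Hydroboration–oxidation with 9-BBN is anti-Markovnikov and engages the monosubstituted vinyl group far faster than the trisubstituted alkene, so only the future C1 is hydroxylated.

Step 3
Reactants: 4 (R)-3,7-dimethyl-3-(triethylsilyloxy)oct-6-en-1-ol
Product: 5 (R)-3,7-dimethyl-3-(triethylsilyloxy)oct-6-enal
Conditions: TEMPO (cat.), PhI(OAc)2, CH2Cl2, rt
Reagents that add atoms: none
Why: Oxoammonium oxidation (TEMPO with a hypervalent iodine co-oxidant) stops at the aldehyde and spares the alkene and silyl ether, and its near-neutral medium avoids β-elimination of the silyloxy group.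

Step 4
Reactants: 5 (R)-3,7-dimethyl-3-(triethylsilyloxy)oct-6-enal; 6 (E)-4-methylpent-2-ene
Product: 9 anti homoallylic alcohol (1R;10S), via allylborane 7 (not isolated), via borinate 8 (not isolated)
Conditions: 6, KOt-Bu, n-BuLi, THF, −78 → −50 °C; (−)-Ipc2BOMe, −78 °C; BF3·OEt2; 5, −78 °C; then NaOH, H2O2, 0 °C → rt
Reagents that add atoms: none
Why: Brown-type asymmetric allylboration: the E allylborane reacts through a chair (Zimmerman–Traxler) transition state with isopropyl equatorial, giving the anti C1/C10 relationship, while the isopinocampheyl groups direct attack to the aldehyde face that gives 1R (hence 1R,10S), reagent control overriding the remote C3 centre.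

Step 5
Reactants: 10 isovanillic acid
Product: 12 4-methoxy-3-(triisopropylsilyloxy)benzoic acid, via bis-silyl derivative 11 (not isolated)
Conditions: i-Pr3SiCl, imidazole, DMF, rt; then AcOH, THF, H2O, rt
Reagents that add atoms: triisopropylsilyl chloride, CC(C)[Si](Cl)(C(C)C)C(C)C
Why: Silyl chloride with imidazole silylates both phenol and acid, and the much more labile silyl ester is hydrolysed by mild aqueous acid, leaving the aryl silyl ether that masks the phenol until the last step.

Step 6
Reactants: 9 anti homoallylic alcohol (1R;10S); 12 4-methoxy-3-(triisopropylsilyloxy)benzoic acid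
Product: 14 C1 aroate ester, via mixed anhydride 13 (not isolated)
Conditions: 12, 2,4,6-Cl3C6H2COCl, Et3N, THF, rt; then 9, DMAP, toluene, rt → 40 °C
Reagents that add atoms: none
Why: Yamaguchi esterification acylates the hindered secondary C1 alcohol through the mixed anhydride and DMAP, installing the acyl group of the target, which has no enolisable hydrogen and deactivates C1–H for step 13.

Step 7
Reactants: 14 C1 aroate ester
Product: 16 C9 aldehyde, via ozonide 15 (not isolated)
Conditions: O3, CH2Cl2, −78 °C (Sudan Red 7B end-point); then PPh3, −78 °C → rt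
Reagents that add atoms: ozone, [O-][O+]=O
Why: Ozonolysis is electrophilic and consumes the electron-rich trisubstituted alkene well before the hindered, ester-flanked vinyl group or the arene, the dye end-point preventing over-ozonation, and PPh3 reduces the ozonide to the aldehyde.

Step 8
Reactants: 16 C9 aldehyde; 17 (E)-but-2-ene
Product: 20 diene alcohol (9R;8S), via crotylborane 18 (not isolated), via borinate 19 (not isolated)
Conditions: 17, KOt-Bu, n-BuLi, THF, −78 → −45 °C; (−)-Ipc2BOMe, −78 °C; BF3·OEt2; 16, −78 °C; then NaBO3·4H2O, THF/H2O, rt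
Reagents that add atoms: none
Why: Brown E-crotylboration through the same chair transition state and ligand antipode gives the anti adduct 9R,8S as one diastereomer; C9 is oxidised in step 11 and C8 is erased in step 14, so this control only ensures that a single macrocycle diastereomer reaches the key step.

Step 9
Reactants: 20 diene alcohol (9R;8S)
Product: 21 cyclodecenol (C6=C7)
Conditions: second-generation Grubbs catalyst (H2IMes)(PCy3)Cl2Ru=CHPh (10 mol %), 1,4-benzoquinone (cat.), toluene (1 mM), 80 °C
Reagents that add atoms: none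
Why: Ring-closing olefin metathesis joins C6 and C7 with loss of ethylene; both vinyl groups sit on branched carbons and dimerise slowly, the quaternary C3 and the branched C1/C10 and C8/C9 pairs fold the chain, high dilution favours the ten-membered ring, and the alkene geometry is irrelevant because it is hydrogenated next.

Step 10
Reactants: 21 cyclodecenol (C6=C7)
Product: 22 cyclodecanol
Conditions: H2 (1 atm), Pd/C, EtOAc, rt
Reagents that add atoms: none
Why: Heterogeneous catalytic hydrogenation saturates the disubstituted ring alkene, making C6 the methylene that the carbenoid will attack, while the aroate, aryl silyl ether and tertiary silyl ether are inert.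

Step 11
Reactants: 22 cyclodecanol
Product: 23 cyclodecanone (C9 ketone)
Conditions: Dess–Martin periodinane, CH2Cl2, 0 °C → rt
Reagents that add atoms: none
Why: Dess–Martin oxidation converts the secondary carbinol into the C9 ketone under nearly neutral conditions that neither epimerise C8 nor cleave the silyl groups.

Step 12
Reactants: 23 cyclodecanone (C9 ketone)
Product: 25 ten-membered α-diazo ketone, via trifluoroacetyl ketone 24 (not isolated)
Conditions: LiN(SiMe3)2, THF, −78 °C; CF3CO2CH2CF3; 5% HCl wash; then MeSO2N3, Et3N, H2O, MeCN, rt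
Reagents that add atoms: methanesulfonyl azide, CS(=O)(=O)N=[N+]=[N-]
Why: Detrifluoroacetylative (Regitz-type) diazo transfer: the amide base removes a proton kinetically from the C5 methylene, not the C8 methine, the trifluoroacetyl ketone is acidic enough for azide transfer under triethylamine, and the activating group leaves as the sulfonamide, the aroate having no α-hydrogen to interfere.

Step 13
Reactants: 25 ten-membered α-diazo ketone
Product: 27 trans-fused hydroazulen-9-one, via cis-fused ketone 26 (not isolated)
Conditions: Rh2(O2CCPh3)4 (2 mol %), CH2Cl2, −78 → 0 °C, slow addition of 25; then DBU (0.2 equiv), rt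
Reagents that add atoms: none
Why: Proposed new method: loss of N2 from 25 on the dirhodium carboxylate gives an electrophilic acyl carbenoid at C5 that inserts, with retention at carbon, into the C6–H bond pointing across the ring through the five-centre array C5–C9–C8–C7–C6, so the cyclopentanone closes in the normal 1,5 mode and the same bond closes the seven-membered ring transannularly along C5–C4–C3–C2–C1–C10–C6. The closest known reactions are the dirhodium-catalysed 1,5-C–H insertion of acyclic α-diazo ketones to cyclopentanones and the transannular C–H insertion of cyclodecylidene carbenes, which have not been combined on a ten-membered α-diazo ketone. C6 is fixed by which diastereotopic hydrogen is delivered: the desired one leaves isopropyl pseudo-equatorial and C7 trans to it, whereas the other gives an all-cis C1/C10/C6 array that must put isopropyl axial or C7 1,3-diaxial to the C1 ester, so the desired hydrogen should react, but this conformational preference is the one unsecured element of the route. C5 is not left to the insertion: the suprafacial event should give the cis-fused ketone 26 first, and DBU then equilibrates the enolisable C5 centre to the trans fusion in which C4, C7 and isopropyl are all pseudo-equatorial (C8 may epimerise as well, which is harmless). Site selectivity needs C6–H to beat C1–H (the other 1,5 site), the tertiary C10–H (1,6) and a 1,2-hydride shift from C4; the aroyloxy group deactivates C1–H and inductively C10–H, the C4 hydrogens are neopentyl and flanked by the electron-withdrawing silyloxy carbon, and bulky triphenylacetate ligands at low temperature are the conditions known to suppress β-hydride migration and to favour methylene over methine insertion.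

Step 14
Reactants: 27 trans-fused hydroazulen-9-one
Product: 29 C8=C9 enol triflate, via lithium enolate 28 (not isolated)
Conditions: LiN(i-Pr)2, THF, −78 °C; then N-(5-chloropyridin-2-yl)bis(trifluoromethanesulfonimide), −78 → −20 °C
Reagents that add atoms: Comins' reagent, Clc1ccc(N(S(=O)(=O)C(F)(F)F)S(=O)(=O)C(F)(F)F)nc1
Why: Kinetic enolate formation and O-triflation: the hindered amide is expected to remove the exposed C8–H (flanked by CH3 and a ring CH2) in preference to the ring-fusion C5–H (flanked by the branched C6 and the neopentyl-type C4), both C8 epimers give the same enolate, and cold trapping prevents equilibration.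

Step 15
Reactants: 29 C8=C9 enol triflate
Product: 30 C8=C9 alkene (C3 silyl ether)
Conditions: Pd(OAc)2 (5 mol %), PPh3, n-Bu3N, HCO2H, DMF, 60 °C
Reagents that add atoms: none
Why: Palladium-catalysed formate reduction of an enol triflate (oxidative addition, formate decarboxylation, reductive elimination) replaces the triflate by hydrogen and gives the trisubstituted C8=C9 alkene without touching C5.

Step 16
Reactants: 30 C8=C9 alkene (C3 silyl ether)
Product: 31 C3 tertiary alcohol
Conditions: PPTS, MeOH, 40 °C
Reagents that add atoms: none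
Why: Acid-catalysed methanolysis removes the alkyl triethylsilyl ether while the aryl triisopropylsilyl ether, stable to mild acid, stays on, freeing the hydroxyl that steers step 17.

Step 17
Reactants: 31 C3 tertiary alcohol
Product: 32 O-silylated epoxide
Conditions: VO(acac)2 (5 mol %), t-BuOOH, CH2Cl2, 0 °C → rt
Reagents that add atoms: tert-butyl hydroperoxide, CC(C)(C)OO
Why: Hydroxyl-directed vanadium-catalysed epoxidation: the C3 hydroxyl, on the same side of the seven-membered ring as C9, binds the vanadium alkylperoxide and delivers oxygen to the alkene face syn to C4, setting C8 and C9 as in the target, and the syn epoxy alcohol cannot cyclise because back-side attack on C9 is geometrically impossible.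

Step 18
Reactants: 32 O-silylated epoxide
Product: 33 CNP0106636.1 (target)
Conditions: Bu4NF, AcOH, THF, 0 °C
Reagents that add atoms: none
Why: Fluoride cleaves the aryl Si–O bond, and acetic acid buffering keeps the phenoxide from attacking the ester or the epoxide.

**Compound list**

1 | (R)-linalool | C=C[C@](C)(O)CCC=C(C)C | starting material
2 | (R)-linalool triethylsilyl ether | C=C[C@](C)(O[Si](CC)(CC)CC)CCC=C(C)C | intermediate
3 | B-alkyl-9-BBN adduct of 2 (boron on the future C1) | C(C[C@](C)(O[Si](CC)(CC)CC)CCC=C(C)C)B1C2CCCC1CCC2 | intermediate (not isolated)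
4 | (R)-3,7-dimethyl-3-(triethylsilyloxy)oct-6-en-1-ol | OCC[C@](C)(O[Si](CC)(CC)CC)CCC=C(C)C | intermediate
5 | (R)-3,7-dimethyl-3-(triethylsilyloxy)oct-6-enal | O=CC[C@](C)(O[Si](CC)(CC)CC)CCC=C(C)C | intermediate
6 | (E)-4-methylpent-2-ene | C/C=C/C(C)C | starting material
7 | B-[(E)-4-methylpent-2-en-1-yl]diisopinocampheylborane | CC(C)/C=C/CB([C@@H]1C[C@@H]2C[C@H]([C@H]1C)C2(C)C)[C@@H]1C[C@@H]2C[C@H]([C@H]1C)C2(C)C | intermediate (not isolated)
8 | diisopinocampheylborinate of 9 | C=C[C@@H]([C@H](OB([C@@H]1C[C@@H]2C[C@H]([C@H]1C)C2(C)C)[C@@H]1C[C@@H]2C[C@H]([C@H]1C)C2(C)C)C[C@](C)(O[Si](CC)(CC)CC)CCC=C(C)C)C(C)C | intermediate (not isolated)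
9 | (3S,4R,6R)-6,10-dimethyl-3-(propan-2-yl)-6-(triethylsilyloxy)undeca-1,9-dien-4-ol (core C1 R, C10 S; hydroxyl and isopropyl anti) | C=C[C@@H]([C@H](O)C[C@](C)(O[Si](CC)(CC)CC)CCC=C(C)C)C(C)C | intermediate
10 | isovanillic acid | COc1ccc(C(=O)O)cc1O | starting material
11 | triisopropylsilyl 4-methoxy-3-(triisopropylsilyloxy)benzoate | COc1ccc(C(=O)O[Si](C(C)C)(C(C)C)C(C)C)cc1O[Si](C(C)C)(C(C)C)C(C)C | intermediate (not isolated)
12 | 4-methoxy-3-(triisopropylsilyloxy)benzoic acid | COc1ccc(C(=O)O)cc1O[Si](C(C)C)(C(C)C)C(C)C | intermediate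
13 | mixed anhydride of 12 with 2,4,6-trichlorobenzoic acid | COc1ccc(C(=O)OC(=O)c2c(Cl)cc(Cl)cc2Cl)cc1O[Si](C(C)C)(C(C)C)C(C)C | intermediate (not isolated)
14 | C1 aroate ester of 9 (Ar′CO2 on C1) | COc1ccc(C(=O)O[C@H](C[C@](C)(O[Si](CC)(CC)CC)CCC=C(C)C)[C@H](C=C)C(C)C)cc1O[Si](C(C)C)(C(C)C)C(C)C | intermediate
15 | ozonide (1,2,4-trioxolane) of the trisubstituted alkene of 14 | COc1ccc(C(=O)O[C@H](C[C@](C)(O[Si](CC)(CC)CC)CCC2OOC(C)(C)O2)[C@H](C=C)C(C)C)cc1O[Si](C(C)C)(C(C)C)C(C)C | intermediate (not isolated)
16 | C9 aldehyde | COc1ccc(C(=O)O[C@H](C[C@](C)(O[Si](CC)(CC)CC)CCC=O)[C@H](C=C)C(C)C)cc1O[Si](C(C)C)(C(C)C)C(C)C | intermediate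
17 | (E)-but-2-ene | C/C=C/C | starting material
18 | B-[(E)-but-2-en-1-yl]diisopinocampheylborane | C/C=C/CB([C@@H]1C[C@@H]2C[C@H]([C@H]1C)C2(C)C)[C@@H]1C[C@@H]2C[C@H]([C@H]1C)C2(C)C | intermediate (not isolated)
19 | diisopinocampheylborinate of 20 | COc1ccc(C(=O)O[C@H](C[C@](C)(O[Si](CC)(CC)CC)CC[C@@H](OB([C@@H]2C[C@@H]3C[C@H]([C@H]2C)C3(C)C)[C@@H]2C[C@@H]3C[C@H]([C@H]2C)C3(C)C)[C@@H](C)C=C)[C@H](C=C)C(C)C)cc1O[Si](C(C)C)(C(C)C)C(C)C | intermediate (not isolated)
20 | diene alcohol: C9 carbinol (9R) and C8 methyl (8S) anti, vinyl groups on C8 and C10 | COc1ccc(C(=O)O[C@H](C[C@](C)(O[Si](CC)(CC)CC)CC[C@@H](O)[C@@H](C)C=C)[C@H](C=C)C(C)C)cc1O[Si](C(C)C)(C(C)C)C(C)C | intermediate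
21 | cyclodecenol: ten-membered ring with C6=C7 (drawn Z; either geometry serves), C9 hydroxyl | COc1ccc(C(=O)O[C@@H]2C[C@](C)(O[Si](CC)(CC)CC)CC[C@@H](O)[C@@H](C)/C=C\[C@@H]2C(C)C)cc1O[Si](C(C)C)(C(C)C)C(C)C | intermediate
22 | cyclodecanol | COc1ccc(C(=O)O[C@@H]2C[C@](C)(O[Si](CC)(CC)CC)CC[C@@H](O)[C@@H](C)CC[C@@H]2C(C)C)cc1O[Si](C(C)C)(C(C)C)C(C)C | intermediate
23 | cyclodecanone (C9 ketone, 8S methyl) | COc1ccc(C(=O)O[C@@H]2C[C@](C)(O[Si](CC)(CC)CC)CCC(=O)[C@@H](C)CC[C@@H]2C(C)C)cc1O[Si](C(C)C)(C(C)C)C(C)C | intermediate
24 | 5-trifluoroacetyl derivative of 23 | COc1ccc(C(=O)O[C@@H]2C[C@](C)(O[Si](CC)(CC)CC)CC(C(=O)C(F)(F)F)C(=O)[C@@H](C)CC[C@@H]2C(C)C)cc1O[Si](C(C)C)(C(C)C)C(C)C | intermediate (not isolated)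
25 | ten-membered α-diazo ketone (C5 diazo, C9 ketone; C1 aroate, C3 triethylsilyl ether) | COc1ccc(C(=O)O[C@@H]2C[C@](C)(O[Si](CC)(CC)CC)CC(=[N+]=[N-])C(=O)[C@@H](C)CC[C@@H]2C(C)C)cc1O[Si](C(C)C)(C(C)C)C(C)C | intermediate (key-step precursor)
26 | cis-fused hydroazulen-9-one (C5 epimer of 27) | COc1ccc(C(=O)O[C@@H]2C[C@](C)(O[Si](CC)(CC)CC)C[C@@H]3[C@@H](C[C@H](C)C3=O)[C@@H]2C(C)C)cc1O[Si](C(C)C)(C(C)C)C(C)C | intermediate (not isolated)
27 | trans-fused hydroazulen-9-one (H5 and H6 trans; drawn as the 8S epimer, methyl cis to H5) | COc1ccc(C(=O)O[C@@H]2C[C@](C)(O[Si](CC)(CC)CC)C[C@H]3[C@@H](C[C@H](C)C3=O)[C@@H]2C(C)C)cc1O[Si](C(C)C)(C(C)C)C(C)C | intermediate (key-step product)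
28 | lithium C8=C9 enolate of 27 | COc1ccc(C(=O)O[C@@H]2C[C@](C)(O[Si](CC)(CC)CC)C[C@H]3[C@@H](CC(C)=C3[O-])[C@@H]2C(C)C)cc1O[Si](C(C)C)(C(C)C)C(C)C.[Li+] | intermediate (not isolated)
29 | C8=C9 enol triflate | COc1ccc(C(=O)O[C@@H]2C[C@](C)(O[Si](CC)(CC)CC)C[C@H]3[C@@H](CC(C)=C3OS(=O)(=O)C(F)(F)F)[C@@H]2C(C)C)cc1O[Si](C(C)C)(C(C)C)C(C)C | intermediate
30 | C8=C9 alkene, C3 triethylsilyl ether | COc1ccc(C(=O)O[C@@H]2C[C@](C)(O[Si](CC)(CC)CC)C[C@H]3[C@@H](CC(C)=C3)[C@@H]2C(C)C)cc1O[Si](C(C)C)(C(C)C)C(C)C | intermediate
31 | C8=C9 alkene, free C3 hydroxyl | COc1ccc(C(=O)O[C@@H]2C[C@](C)(O)C[C@H]3[C@@H](CC(C)=C3)[C@@H]2C(C)C)cc1O[Si](C(C)C)(C(C)C)C(C)C | intermediate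
32 | O-triisopropylsilyl ether of the target (epoxide syn to C4) | COc1ccc(C(=O)O[C@@H]2C[C@](C)(O)C[C@H]3[C@@H](C[C@@]4(C)O[C@@H]34)[C@@H]2C(C)C)cc1O[Si](C(C)C)(C(C)C)C(C)C | intermediate
33 | CNP0106636.1 | COc1ccc(C(=O)O[C@@H]2C[C@](C)(O)C[C@H]3[C@@H](C[C@@]4(C)O[C@@H]34)[C@@H]2C(C)C)cc1O | target

**Step count and risk**

Total step count: 18. Longest linear sequence: 17 (steps 1–4 and 6–18 from 1); step 5 is a one-step branch.

Most likely to fail, in order:

1. Step 13 (Proposed new method). The carbenoid may be diverted by 1,2-hydride migration from C4, may insert into the tertiary C10–H, or may take the wrong C6 hydrogen, which gives a C6 configuration that cannot be repaired later. Fallback with known chemistry: the seven-membered ring is made first and the cyclopentanone is annulated onto it. It sets out from aldehyde 16. α-Methylenation (CH2=NMe2+ I−, Et3N, CH2Cl2) should give the α-methylene aldehyde F1. Ring-closing metathesis of the C5 methylene with the C6 vinyl group (second-generation Grubbs catalyst, toluene, 80 °C) should close the seven-membered ring as the cycloheptenecarbaldehyde F2 (C5=C6). Addition of CH2=C(Me)MgBr at −78 °C should give the dienol F3, and Dess–Martin oxidation the cross-conjugated dienone F4. A silane-interrupted (reductive) Nazarov cyclisation (BF3·OEt2, Et3SiH, CH2Cl2, −78 °C) should then form C6–C7 conrotatorily on the face anti to the C10 isopropyl group and reduce the oxyallyl cation. DBU equilibration of C5 brings the route back at ketone 27. The remaining uncertainty there is the torquoselectivity of the electrocyclisation.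

2. Step 9. Intermolecular metathesis (oligomers) may outrun closure, or the two hindered vinyl groups may fail to meet against the transannular strain of the forming ten-membered ring. Fallback: reductive carbonyl coupling in place of metathesis, setting out from diene alcohol 20. Silylation (Et3SiOTf, 2,6-lutidine) should give the bis(triethylsilyl) ether F5. Ozonolysis of both vinyl groups (O3, then PPh3) should give the dialdehyde F6. McMurry coupling with low-valent titanium (TiCl3(DME)1.5, Zn–Cu, DME, reflux, slow addition) should give the cyclodecene silyl ether F7. PPTS in MeOH at 0 °C should then remove the secondary silyl ether selectively and rejoin the route at cyclodecenol 21. The process to watch is epimerisation of the α-centres C8 and C10 at the dialdehyde stage.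

3. Step 14. Regiocontrol of the enolisation may be lost: proton removal at the ring-fusion C5, which is well aligned with the carbonyl, would give the C5=C9 triflate. Fallback: stereospecific elimination in place of enolate chemistry, setting out from ketone 27 as its 8S epimer (methyl cis to H5; the 8R epimer is returned to the mixture with DBU). Reduction with LiBH(s-Bu)3 (THF, −78 °C) should deliver hydride anti to the C8 methyl and give the C9 carbinol F8, with the hydroxyl cis to the methyl and to H5. Dehydration with Ph2S[OC(CF3)2Ph]2 (Martin sulfurane, CH2Cl2, rt) is an anti elimination, for which only H8 is antiperiplanar (H5 is syn to the leaving group). It should give alkene 30 directly. The weak point is the facial selectivity of the hydride addition.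

**Further compounds**

F1 | step 13 | α-methylene aldehyde (C5=CH2, C9 aldehyde) | COc1ccc(C(=O)O[C@H](C[C@](C)(O[Si](CC)(CC)CC)CC(=C)C=O)[C@H](C=C)C(C)C)cc1O[Si](C(C)C)(C(C)C)C(C)C
F2 | step 13 | cycloheptenecarbaldehyde (seven-membered ring, C5=C6, formyl C9 on C5) | COc1ccc(C(=O)O[C@@H]2C[C@](C)(O[Si](CC)(CC)CC)CC(C=O)=C[C@@H]2C(C)C)cc1O[Si](C(C)C)(C(C)C)C(C)C
F3 | step 13 | dienol (isopropenyl carbinol at C9, mixture at C9) | COc1ccc(C(=O)O[C@@H]2C[C@](C)(O[Si](CC)(CC)CC)CC(C(O)C(C)=C)=C[C@@H]2C(C)C)cc1O[Si](C(C)C)(C(C)C)C(C)C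
F4 | step 13 | cross-conjugated dienone (C5=C6–C9(=O)–C8(Me)=C7H2) | COc1ccc(C(=O)O[C@@H]2C[C@](C)(O[Si](CC)(CC)CC)CC(C(=O)C(C)=C)=C[C@@H]2C(C)C)cc1O[Si](C(C)C)(C(C)C)C(C)C
F5 | step 9 | bis(triethylsilyl) ether of 20 | COc1ccc(C(=O)O[C@H](C[C@](C)(O[Si](CC)(CC)CC)CC[C@@H](O[Si](CC)(CC)CC)[C@@H](C)C=C)[C@H](C=C)C(C)C)cc1O[Si](C(C)C)(C(C)C)C(C)C
F6 | step 9 | dialdehyde (C6 and C7 formyl groups) | COc1ccc(C(=O)O[C@H](C[C@](C)(O[Si](CC)(CC)CC)CC[C@@H](O[Si](CC)(CC)CC)[C@@H](C)C=O)[C@H](C=O)C(C)C)cc1O[Si](C(C)C)(C(C)C)C(C)C
F7 | step 9 | cyclodecene C9 triethylsilyl ether (C6=C7, drawn Z) | COc1ccc(C(=O)O[C@@H]2C[C@](C)(O[Si](CC)(CC)CC)CC[C@@H](O[Si](CC)(CC)CC)[C@@H](C)/C=C\[C@@H]2C(C)C)cc1O[Si](C(C)C)(C(C)C)C(C)C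
F8 | step 14 | C9 carbinol of 27 (hydroxyl cis to the C8 methyl and to H5) | COc1ccc(C(=O)O[C@@H]2C[C@](C)(O[Si](CC)(CC)CC)C[C@H]3[C@@H](C[C@H](C)[C@@H]3O)[C@@H]2C(C)C)cc1O[Si](C(C)C)(C(C)C)C(C)C
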